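**Retrosynthetic overview**
1. Last C–C bond: Stille coupling of a ring-bound (1E,3E)-dienylstannane with the (E)-3-bromoacrylamide of 2-amino-3-hydroxycyclopent-2-enone.
2. Key bond: the enamide C2–N bond. The primary dienamide opens one of the two mirror-related oxiranes of a meso bis-epoxy ketone enantioselectively, and water is then lost. This one step fixes C4, C5 and C6.
3. The meso bis-epoxide comes from double hydroxyl-face epoxidation of a symmetric p-quinol, made from a stannyldienyllithium and p-benzoquinone.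
4. Side pieces: the dienamide from cyclohexanecarbaldehyde (HWE, aminolysis), and the bromoacrylamide from propiolic acid and cyclopentane-1,3-dione.
5. Ring order: all three carbocycles are bought. The only rings formed are the two oxiranes (together, step 3), and one of them is consumed in the C–N step.

Numbering used in the names: C1 = ring ketone (or its ketal), C2 = N-bearing carbon, C3 = vinylic CH, C4 = carbinol carbon, C5/C6 = oxirane carbons (C6 next to C1). The target is (4R,5S,6R), with the oxirane cis to the C4 hydroxyl.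

Assumption: the sense of induction in step 6 cannot be predicted. The pseudoenantiomer of the cinchona salt that leads to (4R,5S,6R)-15 is chosen by trial.

**Step 1**
Reactants: 1 1,4-bis(trimethylsilyl)buta-1,3-diyne
Product: 4 (1E,3E)-1,4-bis(tributylstannyl)buta-1,3-diene, via buta-1,3-diyne 2 (not isolated), via (E)-tributyl(but-1-en-3-ynyl)stannane 3 (not isolated)
Conditions: K2CO3 (0.1 equiv), MeOH–THF, 0 °C; Bu3SnH (2.3 equiv), Et3B/air, 0 °C to rt; concentrate; AIBN, 85 °C
Reagents that add atoms: tributyltin hydride, CCCC[SnH](CCCC)CCCC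
Why: Carbonate-catalysed methanolysis frees the diyne in solution and two radical hydrostannations put tin on the terminal carbons, the reversible stannyl-radical addition at 85 °C draining all isomers to the thermodynamic E,E-diene (radical hydrostannation).

**Step 2**
Reactants: 4 (1E,3E)-1,4-bis(tributylstannyl)buta-1,3-diene; 5 p-benzoquinone
Product: 7 4-hydroxy-4-[(1E,3E)-4-(tributylstannyl)buta-1,3-dien-1-yl]cyclohexa-2,5-dien-1-one, via stannyldienyllithium 6 (not isolated)
Conditions: nBuLi (1.0 equiv), THF, −78 °C; cannulate into 5 (1.5 equiv), THF, −78 °C; AcOH quench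
Reagents that add atoms: none
Why: Tin–lithium exchange of one stannyl group keeps the alkene geometry and the hard vinyllithium adds 1,2 to one quinone carbonyl at −78 °C (organolithium 1,2-addition); the product has a mirror plane, so no stereocentre arises yet.

**Step 3**
Reactants: 7 4-hydroxy-4-[(1E,3E)-4-(tributylstannyl)buta-1,3-dien-1-yl]cyclohexa-2,5-dien-1-one
Product: 9 meso-(2S,3R,4s,5S,6R)-2,3:5,6-diepoxy-4-hydroxy-4-[(1E,3E)-4-(tributylstannyl)buta-1,3-dien-1-yl]cyclohexan-1-one (both oxiranes cis to the hydroxyl), via syn-monoepoxide 8 (not isolated)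
Conditions: tBuOOH (5.5 M in decane, 3 equiv), BnNMe3OH (0.2 equiv), THF, −20 to 0 °C
Reagents that add atoms: tert-butyl hydroperoxide, CC(C)(C)OO
Why: Double Weitz–Scheffer epoxidation: the peroxide anion attacks only the two electron-poor enone bonds, not the dienylstannane, and comes in on the face of the small, hydrogen-bonding hydroxyl and away from the dienyl chain, so C2, C3, C5 and C6 are all set cis to OH and the product is meso.

**Step 4**
Reactants: 10 cyclohexanecarbaldehyde; 11 triethyl (E)-4-phosphonocrotonate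
Product: 12 ethyl (2E,4E)-5-cyclohexylpenta-2,4-dienoate
Conditions: LiN(SiMe3)2, THF, −78 °C to rt
Reagents that add atoms: none
Why: The vinylogous Horner–Wadsworth–Emmons olefination of a stabilised phosphonate with a branched aldehyde gives the new alkene E and keeps the crotonate alkene E.

**Step 5**
Reactants: 12 ethyl (2E,4E)-5-cyclohexylpenta-2,4-dienoate
Product: 13 (2E,4E)-5-cyclohexylpenta-2,4-dienamide
Conditions: Me3Al, NH4Cl, toluene, 0 to 50 °C; aq HCl work-up
Reagents that add atoms: ammonium chloride, [NH4+].[Cl-]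
Why: In this Weinreb-type aminolysis the aluminium amide made in the flask attacks the ester carbonyl faster than it adds in conjugate fashion, so the diene geometry is untouched.

**Step 6 (key step)**
Reactants: 9 meso-2,3:5,6-diepoxy-4-hydroxy-4-[(1E,3E)-4-(tributylstannyl)buta-1,3-dien-1-yl]cyclohexan-1-one; 13 (2E,4E)-5-cyclohexylpenta-2,4-dienamide
Product: 15 (2E,4E)-5-cyclohexyl-N-{(4R,5S,6R)-5,6-epoxy-4-hydroxy-1-oxo-4-[(1E,3E)-4-(tributylstannyl)buta-1,3-dien-1-yl]cyclohex-2-en-2-yl}penta-2,4-dienamide, via trans-amido alcohol 14 (not isolated)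
Conditions: N-(9-anthracenylmethyl)cinchonidinium or N-(9-anthracenylmethyl)cinchoninium bromide (10 mol%, pseudoenantiomer chosen for the (4R,5S,6R) product), powdered Cs2CO3 (1.5 equiv), 4 Å MS, toluene–CH2Cl2 4:1, −10 °C, then rt 2 h; pH 7 buffer
Reagents that add atoms: none
Why: Proposed new method: powdered Cs2CO3 deprotonates 13 only at the solid surface and the chiral ammonium cation carries the amidate into toluene as a tight ion pair while its free 9-hydroxyl (too weakly acidic to be quenched by the amidate) hydrogen-bonds to the ketone and one oxirane oxygen of 9, so SN2 attack through nitrogen, anti to the oxirane, occurs at only one of the two enantiotopic α-keto carbons (C2 rather than C6; C3 and C5 are neopentyl and lack carbonyl activation) to give 14, whose C2–H, now flanked by ketone and amide nitrogen, is lost together with the C3 hydroxyl by E1cB dehydration; breaking the mirror plane this way turns C4, C5 and C6 into the (4R,5S,6R) stereocentres in a single C–N bond formation, and the reaction stops at mono-opening because the product is held as its delocalised N-anion, which switches off the carbonyl activation of C6; the closest known reaction types are the α-opening and dehydration of 2,3-epoxycyclohexanones with azide, thiolates or secondary amines to 2-heteroatom enones, the catalytic desymmetrisation of simple meso-epoxides with carbamates or anilines, and asymmetric phase-transfer N-alkylation, none of which has been shown for a carboxamide on a bis-epoxy ketone.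

**Step 7**
Reactants: 16 propiolic acid
Product: 17 (E)-3-bromoacrylic acid
Conditions: 48% aq HBr, 95 °C; crystallise on cooling
Reagents that add atoms: hydrogen bromide, Br
Why: Conjugate hydrobromination of the ynoic acid puts bromine on the β-carbon, and at 95 °C the first-formed Z-acid equilibrates to the crystalline E-acid.

**Step 8**
Reactants: 18 cyclopentane-1,3-dione
Product: 19 3-hydroxy-2-nitrocyclopent-2-en-1-one (enol form of 2-nitrocyclopentane-1,3-dione)
Conditions: fuming HNO3, AcOH, 10 °C
Reagents that add atoms: nitric acid, O[N+](=O)[O-]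
Why: Electrophilic nitration of the enolised 1,3-dione takes place at C2, its only nucleophilic carbon.

**Step 9**
Reactants: 19 3-hydroxy-2-nitrocyclopent-2-en-1-one
Product: 20 2-amino-3-hydroxycyclopent-2-en-1-one hydrochloride
Conditions: H2 (1 atm), 10% Pd/C, EtOH, conc. HCl, rt
Reagents that add atoms: hydrogen chloride, Cl
Why: Catalytic hydrogenation reduces the nitro group, and the acid traps the air-sensitive amino enol as its stable salt.

**Step 10**
Reactants: 17 (E)-3-bromoacrylic acid; 20 2-amino-3-hydroxycyclopent-2-en-1-one hydrochloride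
Product: 22 (E)-3-bromo-N-(2-hydroxy-5-oxocyclopent-1-en-1-yl)acrylamide, via (E)-3-bromoacryloyl chloride 21 (not isolated)
Conditions: (COCl)2, DMF (cat.), CH2Cl2, 0 °C to rt; concentrate; 20, NaHCO3, THF–H2O, 0 °C; 1 M HCl to pH 2
Reagents that add atoms: none
Why: Acid chloride formation and Schotten–Baumann N-acylation; any enol O-acyl product shifts its acyl group to nitrogen, and the weak inorganic base does not add to the β-bromo carbon, so the E-bromoalkene survives.

**Step 11**
Reactants: 15 the (4R,5S,6R)-stannane of step 6; 22 (E)-3-bromo-N-(2-hydroxy-5-oxocyclopent-1-en-1-yl)acrylamide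
Product: 23 target CNP0111189.1, (2E,4E)-5-cyclohexyl-N-[(4R,5S,6R)-5,6-epoxy-4-hydroxy-4-{(1E,3E,5E)-7-[(2-hydroxy-5-oxocyclopent-1-en-1-yl)amino]-7-oxohepta-1,3,5-trien-1-yl}-1-oxocyclohex-2-en-2-yl]penta-2,4-dienamide
Conditions: PdCl2(MeCN)2 (5 mol%), DMF, rt, dark
Reagents that add atoms: none
Why: The Stille coupling (the divalent palladium precatalyst is reduced by the stannane to zerovalent palladium) runs at rt without base, keeps the geometry at both sp2 carbons, tolerates the free hydroxyl, enol and epoxy ketone, and touches no stereocentre.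

**Compound list**
1 | 1,4-bis(trimethylsilyl)buta-1,3-diyne | C[Si](C)(C)C#CC#C[Si](C)(C)C | starting material
2 | buta-1,3-diyne (in solution only) | C#CC#C | intermediate
3 | (E)-tributyl(but-1-en-3-ynyl)stannane | C#C/C=C/[Sn](CCCC)(CCCC)CCCC | intermediate
4 | (1E,3E)-1,4-bis(tributylstannyl)buta-1,3-diene | CCCC[Sn](CCCC)(CCCC)/C=C/C=C/[Sn](CCCC)(CCCC)CCCC | intermediate
5 | p-benzoquinone | O=C1C=CC(=O)C=C1 | starting material
6 | (1E,3E)-4-(tributylstannyl)buta-1,3-dienyllithium | [Li]/C=C/C=C/[Sn](CCCC)(CCCC)CCCC | intermediate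
7 | 4-hydroxy-4-[(1E,3E)-4-(tributylstannyl)buta-1,3-dien-1-yl]cyclohexa-2,5-dien-1-one | O=C1C=CC(O)(/C=C/C=C/[Sn](CCCC)(CCCC)CCCC)C=C1 | intermediate
8 | rac-(4R*,5S*,6R*)-5,6-epoxy-4-hydroxy-4-[(1E,3E)-4-(tributylstannyl)buta-1,3-dien-1-yl]cyclohex-2-en-1-one, oxirane cis to OH (one enantiomer drawn) | C1=C[C@](O)(/C=C/C=C/[Sn](CCCC)(CCCC)CCCC)[C@H]2O[C@H]2C1=O | intermediate
9 | meso-(2S,3R,4s,5S,6R)-2,3:5,6-diepoxy-4-hydroxy-4-[(1E,3E)-4-(tributylstannyl)buta-1,3-dien-1-yl]cyclohexan-1-one, both oxiranes cis to OH | O=C1[C@H]2O[C@H]2[C@](O)(/C=C/C=C/[Sn](CCCC)(CCCC)CCCC)[C@H]3O[C@@H]13 | intermediate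
10 | cyclohexanecarbaldehyde | O=CC1CCCCC1 | starting material
11 | triethyl (E)-4-phosphonocrotonate | CCOC(=O)/C=C/CP(=O)(OCC)OCC | starting material
12 | ethyl (2E,4E)-5-cyclohexylpenta-2,4-dienoate | CCOC(=O)/C=C/C=C/C1CCCCC1 | intermediate
13 | (2E,4E)-5-cyclohexylpenta-2,4-dienamide | NC(=O)/C=C/C=C/C1CCCCC1 | intermediate
14 | (2E,4E)-5-cyclohexyl-N-{(2R,3R,4R,5S,6R)-5,6-epoxy-3,4-dihydroxy-1-oxo-4-[(1E,3E)-4-(tributylstannyl)buta-1,3-dien-1-yl]cyclohex-2-yl}penta-2,4-dienamide (N trans to the C3 hydroxyl) | O=C1[C@H](NC(=O)/C=C/C=C/C3CCCCC3)[C@@H](O)[C@](O)(/C=C/C=C/[Sn](CCCC)(CCCC)CCCC)[C@H]2O[C@@H]12 | intermediate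
15 | (2E,4E)-5-cyclohexyl-N-{(4R,5S,6R)-5,6-epoxy-4-hydroxy-1-oxo-4-[(1E,3E)-4-(tributylstannyl)buta-1,3-dien-1-yl]cyclohex-2-en-2-yl}penta-2,4-dienamide | O=C(/C=C/C=C/C1CCCCC1)NC1=C[C@](O)(/C=C/C=C/[Sn](CCCC)(CCCC)CCCC)[C@H]2O[C@H]2C1=O | intermediate
16 | propiolic acid | C#CC(=O)O | starting material
17 | (E)-3-bromoacrylic acid | OC(=O)/C=C/Br | intermediate
18 | cyclopentane-1,3-dione | O=C1CCC(=O)C1 | starting material
19 | 3-hydroxy-2-nitrocyclopent-2-en-1-one | O=C1CCC(O)=C1[N+](=O)[O-] | intermediate
20 | 2-amino-3-hydroxycyclopent-2-en-1-one hydrochloride | Cl.NC1=C(O)CCC1=O | intermediate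
21 | (E)-3-bromoacryloyl chloride | O=C(Cl)/C=C/Br | intermediate
22 | (E)-3-bromo-N-(2-hydroxy-5-oxocyclopent-1-en-1-yl)acrylamide | O=C(/C=C/Br)NC1=C(O)CCC1=O | intermediate
23 | target CNP0111189.1, (4R,5S,6R) | O=C(/C=C/C=C/C1CCCCC1)NC1=C[C@](O)(/C=C/C=C/C=C/C(=O)NC2=C(O)CCC2=O)[C@H]2O[C@H]2C1=O | target

**Totals**
Total step count: 11. Longest linear sequence: 5 steps (1 → 2 → 3 → 6 → 11).

**Three steps most likely to fail**

Step 6 (the new step). The risks are low ee, attack through the amide oxygen, and base-induced breakdown of 9.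
- The fallback uses known chemistry only. It sets out from 12 and 4 and comes back at 15.
- Ester 12 is joined to commercial 2,5-dimethoxyaniline with Me3Al to give the anilide (2E,4E)-5-cyclohexyl-N-(2,5-dimethoxyphenyl)penta-2,4-dienamide F1.
- PhI(OAc)2 in MeOH oxidises it to the quinone monoketal (2E,4E)-5-cyclohexyl-N-(6,6-dimethoxy-3-oxocyclohexa-1,4-dien-1-yl)penta-2,4-dienamide F2.
- Asymmetric Weitz–Scheffer epoxidation of the unsubstituted enone bond follows, with tBuOOH and NaOH in toluene under phase transfer by N-benzylcinchonidinium or N-benzylcinchoninium chloride (whichever pseudoenantiomer gives the drawn configuration). After recrystallisation this gives (2E,4E)-5-cyclohexyl-N-[(5S,6R)-5,6-epoxy-1,1-dimethoxy-4-oxocyclohex-2-en-2-yl]penta-2,4-dienamide F3.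
- After N–H deprotonation with LiN(SiMe3)2, dienyllithium 6 (made from 4 as in step 2) adds to the ketone on the face away from the oxirane. The product is (2E,4E)-5-cyclohexyl-N-{(4R,5S,6R)-5,6-epoxy-4-hydroxy-1,1-dimethoxy-4-[(1E,3E)-4-(tributylstannyl)buta-1,3-dien-1-yl]cyclohex-2-en-2-yl}penta-2,4-dienamide F4.
- Montmorillonite K10 in CH2Cl2 removes the ketal and gives 15.

Step 2. The risks are electron transfer from the vinyllithium to the quinone, double addition, and acid-triggered dienone–phenol rearrangement of 7.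
- The fallback replaces the free quinone by a masked one. It sets out from 4 and comes back at 7.
- Dienyllithium 6 is made from 4 as before and added to commercial 4,4-dimethoxycyclohexa-2,5-dien-1-one, which has only one carbonyl and is much harder to reduce. This gives 4,4-dimethoxy-1-[(1E,3E)-4-(tributylstannyl)buta-1,3-dien-1-yl]cyclohexa-2,5-dien-1-ol F5.
- Montmorillonite K10 in wet CH2Cl2 then frees the ketone to give 7 without protodestannylation.

Step 11. The risks are protodestannylation or homocoupling of 15, and loss of the light- and base-sensitive polyene while tin residues are removed.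
- The fallback inverts the polarity and replaces the Stille coupling by a Heck coupling. It sets out from 15 and 20 and comes back at 23.
- I2 (1.0 equiv) in CH2Cl2 at 0 °C converts 15 with retention into (2E,4E)-5-cyclohexyl-N-{(4R,5S,6R)-5,6-epoxy-4-hydroxy-4-[(1E,3E)-4-iodobuta-1,3-dien-1-yl]-1-oxocyclohex-2-en-2-yl}penta-2,4-dienamide F6, from which tin is removed before the last step.
- Salt 20 is acylated with acryloyl chloride and NaHCO3 to give N-(2-hydroxy-5-oxocyclopent-1-en-1-yl)acrylamide F7.
- Heck coupling of the two under Jeffery conditions (Pd(OAc)2, Bu4NCl, NaHCO3, DMF, rt) gives 23 with the new alkene E.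

**Further compounds**
F1 | step 6 | (2E,4E)-5-cyclohexyl-N-(2,5-dimethoxyphenyl)penta-2,4-dienamide | COc1ccc(OC)c(NC(=O)/C=C/C=C/C2CCCCC2)c1
F2 | step 6 | (2E,4E)-5-cyclohexyl-N-(6,6-dimethoxy-3-oxocyclohexa-1,4-dien-1-yl)penta-2,4-dienamide | COC1(OC)C=CC(=O)C=C1NC(=O)/C=C/C=C/C1CCCCC1
F3 | step 6 | (2E,4E)-5-cyclohexyl-N-[(5S,6R)-5,6-epoxy-1,1-dimethoxy-4-oxocyclohex-2-en-2-yl]penta-2,4-dienamide | O=C(/C=C/C=C/C1CCCCC1)NC1=CC(=O)[C@H]2O[C@H]2C1(OC)OC
F4 | step 6 | (2E,4E)-5-cyclohexyl-N-{(4R,5S,6R)-5,6-epoxy-4-hydroxy-1,1-dimethoxy-4-[(1E,3E)-4-(tributylstannyl)buta-1,3-dien-1-yl]cyclohex-2-en-2-yl}penta-2,4-dienamide | O=C(/C=C/C=C/C1CCCCC1)NC1=C[C@](O)(/C=C/C=C/[Sn](CCCC)(CCCC)CCCC)[C@H]2O[C@H]2C1(OC)OC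
F5 | step 2 | 4,4-dimethoxy-1-[(1E,3E)-4-(tributylstannyl)buta-1,3-dien-1-yl]cyclohexa-2,5-dien-1-ol | COC1(OC)C=CC(O)(/C=C/C=C/[Sn](CCCC)(CCCC)CCCC)C=C1
F6 | step 11 | (2E,4E)-5-cyclohexyl-N-{(4R,5S,6R)-5,6-epoxy-4-hydroxy-4-[(1E,3E)-4-iodobuta-1,3-dien-1-yl]-1-oxocyclohex-2-en-2-yl}penta-2,4-dienamide | O=C(/C=C/C=C/C1CCCCC1)NC1=C[C@](O)(/C=C/C=C/I)[C@H]2O[C@H]2C1=O
F7 | step 11 | N-(2-hydroxy-5-oxocyclopent-1-en-1-yl)acrylamide | C=CC(=O)NC1=C(O)CCC1=O
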